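I started from the amounts: the ochre flask, the very flask asked about, held 1.1 M of solid substrate, the limiting reagent here, and the colder teal run stood beside it.

| flask | solid substrate | temperature | remark | time |
|---|---|---|---|---|
| ochre | 1.1 M | 25 °C | the very flask that is asked about, followed so far |  |
| teal | 0.74 M | 10 °C | run made earlier |  |
| flask | 1.1 M | 25 °C |  | 3.0 d |

- ochre (time / h: target / %, solid substrate / %): 10.0: 21.8, 42.2; 20.0: 32.2, 0; 30.0: 31.3, 0; 40.0: 31.6, 0; 50.0: 31.6, 0; 60.0: 32.9, 0
- teal (time / h: target / %, solid substrate / %): 0.417: 0.1, 96.4; 1.00: 0.5, 91.5; 2.00: 4.1, 86.2; 3.00: 7.2, 80.2; 4.00: 10.7, 72.6; 6.00: 15.8, 60.6

(scatter of a reading: 0.5 percentage points)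

- percent here means solid substrate units held: one side product B counts as two
- solid substrate is a solid; its amount is given per volume of the solution
- target taken out counts as made
- reactions considered so far: solid substrate <-> starting material; starting material + target -> side product B; starting material <-> intermediate A; intermediate B -> side product A; intermediate A -> target; starting material -> intermediate B
- at the start none of the solid substrate is in solution

- north-west: change nothing and wait 6.0 d more
- south-east: at 3.0 d raise the temperature by 20 K, then wait 6.0 d
- west: at 3.0 d take out 90% of the target then present, then wait 6.0 d

- target, in percent of the solid substrate first charged, at 3.0 d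
- what to do for the largest gain in target; "none" if nothing gains more than 2 percentage points (north-west / south-east / west / none)
- target present, with what was taken out counted in, in percent of the solid substrate first charged, after north-west
- target present, with what was taken out counted in, in percent of the solid substrate first charged, after south-east

In the ochre run 42.2% of the solid still stood at 10.0 h, so it had entered solution at about 0.0636 M h⁻¹, and I reckoned a clearing time of 17.3 h, the charge divided by that rate, which the reading of 0% at 20.0 h bore out. For a bound from above, I took the target made per solid dissolved at 10.0 h, a reading of 37.7%, which the whole charge would reach if it went on the same way. I tightened this to the highest later reading, 32.9%, since in the teal run target rose from 0.5% at 1.00 h to 4.1% at 2.00 h, a hold-up in solution far shorter than the wait. For a bound from below, I took the lowest later reading, 31.3%: the listed reaction that uses up target also needs starting material, and the solid that feeds it read 0% at 20.0 h. My bracket was therefore 1.6 percentage points wide, against the 2 points an option must gain, and with the feed ended at the clearing time, I expected waiting, heating and taking out to gain nothing.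

The forecast gave 32% at 3.0 d, a figure inside my bracket, then 32% after north-west and 32% after south-east, with none as the choice, saying “the flask is therefore finished”.

The flask gave 32.2%, then 32.2% after north-west and 32.2% after south-east, and the choice was none, with west gaining 0 points.

    solid substrate ⇌ starting material, rate k1*(cs1 - [starting material]) while solid is left; crystals form when [starting material] > cs1 (solubility = 0.0810 M, k = 0.0148 min⁻¹)
    starting material + target → side product B (k = 0.0854 M⁻¹ min⁻¹, Ea = 52.0 kJ mol⁻¹)
    starting material ⇌ intermediate A (K = 0.670, k = 0.917 min⁻¹, Ea = 82.0 kJ mol⁻¹, ΔH = −39.0 kJ mol⁻¹)
    intermediate B → side product A (k = 0.457 min⁻¹, Ea = 94.0 kJ mol⁻¹)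
    intermediate A → target (k = 0.0845 min⁻¹, Ea = 98.0 kJ mol⁻¹)
    starting material → intermediate B (k = 0.0418 min⁻¹, Ea = 92.0 kJ mol⁻¹)
    (constants at 25 °C)

The clearing time of 17.3 h lies well inside the 72.0 h of this flask, and at 36.0 h the solid already stood at 0% and target at 32.2%. The main reason that target stood so low in this flask was the back reaction of intermediate A to starting material: the run without it reached 87.7% rather than 32.2% at 3.0 d, which accounts for 82% of what is missing. The same rate gives the neighbour charged with 1.9 M a clearing time of 29.9 h, inside its 72.0 h, and that neighbour ended with 0% of its charge still there, 40.5% in side product B and 24.4% in target.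

(The readings were generated by integration from invented constants; scatter was added.)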